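Readings and results were computed for substances that don't exist; the scatter is artificial.

It is tempting to read conversion from the target column, but what is asked is how much electrophile has gone, and target is one place it goes to.

in all of them: electrophile 0.078 M; nucleophile 0.234 M

| run | free base | remark | time |
|---|---|---|---|
| west | 0.064 M | run made earlier |  |
| north-east | 0.089 M | run made earlier |  |
| maple | 0.0860 M |  | 6.0 h |
| cedar | 0.110 M |  | 6.0 h |

| run | time / h | electrophile / % | target / % |
|---|---|---|---|
| west | 0.667 | 86.0 | 13.2 |
| west | 1.33 | 74.0 | 25.5 |
| west | 2.00 | 65.8 | 31.9 |
| west | 3.00 | 56.0 | 40.3 |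
| west | 4.00 | 48.1 | 45.6 |
| north-east | 0.667 | 85.7 | 14.3 |
| north-east | 1.33 | 74.4 | 24.3 |
| north-east | 2.00 | 65.4 | 30.6 |
| north-east | 3.00 | 56.4 | 38.7 |
| north-east | 4.00 | 48.2 | 43.8 |

(scatter of a reading: 0.5 percentage points)



* part of the electrophile that has reacted at the end, maple
* part of the electrophile that has reacted at the end, cedar
* what raising the concentration of free base from its lowest to its highest value here does to the part of the electrophile that has reacted (changes below 5 percentage points count as none) (it rises / no change / it falls)

So we keep a ledger of the electrophile, the limiting reagent (0.078 M against 0.234 M of nucleophile), in percent of its charge. At the last reading, 4.00 h, the entries are: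

west: electrophile 48.1%, target 45.6%, unread 6.30%

north-east: electrophile 48.2%, target 43.8%, unread 8.00%

The unread entry is larger in north-east, with 0.089 M of free base against 0.064 M. The electrophile entries, however, differ by 0.1 percentage points, less than the scatter of 0.5 points. Free base therefore seems to act on the books after the electrophile has left, and we follow the first entry.

That entry slows as it falls, so we replace the curve by one mean. Let E be the fraction left and s the rise of the reciprocal of E per hour, from its starting value of 1. Averaged over both runs:

s = 0.269 h⁻¹

This s is the mean pace. Carried to 6.0 h, it leaves E as the reciprocal of 1 + st, so the part reacted is: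

61.8%

West at 2.00 h gives a pace of 0.260 h⁻¹ and then 60.9%, a spread of 0.90 points from the figure above, and that one reading carries its own scatter. We expect the same figure for maple and cedar, though cedar's 0.110 M of free base lies beyond the runs.

The forecast gives 62% for maple, 62% for cedar and no change, holding that “consumption looks zero order in base across this range”.

The simulation gives 62.2% for maple and 62.2% for cedar, so no change, with a change of 0.011 points.

    free base + target → over-reaction product A (k = 1.40 L mol⁻¹ h⁻¹)
    2 nucleophile → homo dimer (k = 0.310 L mol⁻¹ h⁻¹)
    electrophile + nucleophile → acid set free + target (k = 1.10 L mol⁻¹ h⁻¹)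
    target → over-reaction product B (k = 7.20 × 10⁻⁵ h⁻¹)
    acid set free + free base ⇌ salt of the base, settled at all times (K = 22000 L mol⁻¹)
    nucleophile + acid set free ⇌ protonated nucleophile, settled at all times (K = 43.0 L mol⁻¹)

The forecast and the flasks agree. At 6.00 h, maple holds electrophile 37.8%, target 49.5% and over-reaction product A 12.7%, while cedar holds 37.8%, 44.3% and 17.9%. Maple's electrophile gives a pace of 0.274 h⁻¹, against 0.269 h⁻¹ from the runs. The neighbouring flask is maple read at 10 h, where the pace from the runs predicts 72.9% reacted. That flask has reacted 73.9%, and its books hold electrophile 26.1%, target 55.2% and over-reaction product A 18.7%.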